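## Retrosynthetic overview

- The target is released last by a lipase (a carboxylic-ester hydrolase), which removes the 4'-O-acetate at neutral pH so that the base-labile C2 centre and the acid-labile geranyl ether both survive.
- The C2–aryl bond, and with it the only stereocentre, comes from a rhodium-catalysed asymmetric 1,4-addition of an achiral arylboronic acid to a 2-unsubstituted chromone.
- The chromone carries both geranyl groups already; the O-geranyl ether is made by alkylating the 7-OH of 8-geranyl-5,7-dihydroxychromone, whose 5-OH is chelated.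
- The pyranone is closed through the single free phenol of a bis-MOM C-geranyl acetophenone, which fixes 8- over 6-geranyl regiochemistry.
- The C-geranyl group comes from direct C-alkylation of phloroacetophenone. Ring order: ring A is bought, ring C is closed on it, ring B is attached last.

Assumption: "geranyl" always means (2E)-3,7-dimethylocta-2,6-dien-1-yl, flavonoid numbering is used, and the target is read as (2S)-5,4'-dihydroxy-7-geranyloxy-8-geranylflavanone.

## Route

Step 1
Reactants: 1 1-(2,4,6-trihydroxyphenyl)ethanone (phloroacetophenone); 2 geranyl bromide [(2E)-1-bromo-3,7-dimethylocta-2,6-diene]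
Product: 3 1-{3-[(2E)-3,7-dimethylocta-2,6-dien-1-yl]-2,4,6-trihydroxyphenyl}ethanone
Conditions: K2CO3 (1.0 equiv), acetone, reflux, 6 h (1 in 1.5-fold excess over 2)
Reagents that add atoms: none
Why: Base-mediated C-allylation of the phloroglucinol nucleus (phenoxide C-alkylation, SN2 at the primary allylic bromide) gives one mono-C-alkyl isomer because the ring is symmetric, and the E olefin is untouched; this is the known preparation of this natural acylphloroglucinol, modest in yield but reproducible.

Step 2
Reactants: 3 1-{3-geranyl-2,4,6-trihydroxyphenyl}ethanone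
Product: 4 1-{3-geranyl-2-hydroxy-4,6-bis(methoxymethoxy)phenyl}ethanone
Conditions: MOMCl (2.2 equiv), K2CO3 (3 equiv), acetone, 0 °C to rt
Reagents that add atoms: chloromethyl methyl ether (MOMCl), COCCl
Why: Williamson-type acetal etherification takes the acidic 4-OH and the unhindered 6-OH, while the 2-OH, wedged between acetyl and geranyl and locked in the carbonyl hydrogen bond, stays free (minor regioisomer removed by chromatography, assignment checked by HMBC).

Step 3
Reactants: 4 1-{3-geranyl-2-hydroxy-4,6-bis(methoxymethoxy)phenyl}ethanone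
Product: 6 8-geranyl-5,7-bis(methoxymethoxy)-4H-chromen-4-one, via enaminone 5 (not isolated)
Conditions: Me2NCH(OMe)2 (3 equiv), toluene, 95 °C, 3 h; evaporate; then 1 M aq HCl, CH2Cl2, rt, 30 min
Reagents that add atoms: N,N-dimethylformamide dimethyl acetal, COC(OC)N(C)C
Why: Enaminone formation from the methyl ketone followed by acid-promoted oxa-Michael addition–elimination (chromone annulation) can only use the free 2-OH next to the geranyl group, so the 8-geranyl pattern is locked in; brief dilute acid at rt leaves MOM ethers and olefins alone.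

Step 4
Reactants: 6 8-geranyl-5,7-bis(methoxymethoxy)-4H-chromen-4-one
Product: 7 8-geranyl-5,7-dihydroxy-4H-chromen-4-one
Conditions: 3 M aq HCl/MeOH (1:5), 50 °C, about 2 h (stop at full conversion)
Reagents that add atoms: none
Why: Acid-catalysed acetal cleavage on an achiral, acid-stable chromone, under conditions used for MOM removal from C-prenyl and C-geranyl flavonoids (over-long heating would cyclise 7-OH onto the geranyl olefin).

Step 5
Reactants: 7 8-geranyl-5,7-dihydroxy-4H-chromen-4-one; 2 geranyl bromide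
Product: 8 8-geranyl-7-geranyloxy-5-hydroxy-4H-chromen-4-one
Conditions: K2CO3 (1.5 equiv), acetone, 45 °C
Reagents that add atoms: none
Why: Williamson ether synthesis is selective for the 7-OH because the 5-OH is chelated to the C4 carbonyl, the deactivated chromone ring does not C-alkylate, and SN2 at the primary allylic carbon keeps the E geometry.

Step 6
Reactants: 8 8-geranyl-7-geranyloxy-5-hydroxy-4H-chromen-4-one; 9 (4-acetoxyphenyl)boronic acid (3 equiv)
Product: 10 4-[(2S)-8-geranyl-7-geranyloxy-5-hydroxy-4-oxochroman-2-yl]phenyl acetate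
Conditions: [Rh(OH)(cod)]2 (2.5 mol %), (S)-MeO-F12-BIPHEP [(S)-(6,6'-dimethoxybiphenyl-2,2'-diyl)bis[bis(3,4,5-trifluorophenyl)phosphine], 5.5 mol %], degassed toluene/H2O (10:1), 40 °C, 12 h
Reagents that add atoms: none
Why: Hayashi–Miyaura asymmetric 1,4-addition: the aryl group passes from boron to monovalent rhodium and inserts into C2=C3 of the chromone, the (S)-bisphosphine shielding one enone face so that C2 forms as (2S) (same quadrant model as (S)-BINAP with 2-cyclohexenone), and water protonates the rhodium enolate; trisubstituted olefins and the aryl acetate are inert.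

Step 7
Reactants: 10 4-[(2S)-8-geranyl-7-geranyloxy-5-hydroxy-4-oxochroman-2-yl]phenyl acetate
Product: 11 (2S)-8-geranyl-7-geranyloxy-5-hydroxy-2-(4-hydroxyphenyl)chroman-4-one (target)
Conditions: immobilised lipase B from Candida antarctica, n-BuOH (5 equiv), MTBE, 40 °C, 12–24 h
Reagents that add atoms: none
Why: Lipase-catalysed transesterification (alcoholysis) of the unhindered aryl acetate runs at neutral pH in organic solvent, so there is no phenoxide-driven ring opening at C2 and no acid to cleave the geranyl ether; the stereocentre is not touched.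

## Compound list

1 | 1-(2,4,6-trihydroxyphenyl)ethanone (phloroacetophenone) | CC(=O)c1c(O)cc(O)cc1O | starting material
2 | geranyl bromide, (2E)-1-bromo-3,7-dimethylocta-2,6-diene | CC(C)=CCC/C(C)=C/CBr | starting material
3 | 1-{3-[(2E)-3,7-dimethylocta-2,6-dien-1-yl]-2,4,6-trihydroxyphenyl}ethanone | CC(=O)c1c(O)cc(O)c(C/C=C(\C)CCC=C(C)C)c1O | intermediate
4 | 1-{3-geranyl-2-hydroxy-4,6-bis(methoxymethoxy)phenyl}ethanone | CC(=O)c1c(OCOC)cc(OCOC)c(C/C=C(\C)CCC=C(C)C)c1O | intermediate
5 | (2E)-3-(dimethylamino)-1-{3-geranyl-2-hydroxy-4,6-bis(methoxymethoxy)phenyl}prop-2-en-1-one (enaminone, not isolated) | CN(C)/C=C/C(=O)c1c(OCOC)cc(OCOC)c(C/C=C(\C)CCC=C(C)C)c1O | intermediate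
6 | 8-geranyl-5,7-bis(methoxymethoxy)-4H-chromen-4-one | O=c1ccoc2c(C/C=C(\C)CCC=C(C)C)c(OCOC)cc(OCOC)c12 | intermediate
7 | 8-geranyl-5,7-dihydroxy-4H-chromen-4-one | O=c1ccoc2c(C/C=C(\C)CCC=C(C)C)c(O)cc(O)c12 | intermediate
8 | 8-geranyl-7-geranyloxy-5-hydroxy-4H-chromen-4-one | O=c1ccoc2c(C/C=C(\C)CCC=C(C)C)c(OC/C=C(\C)CCC=C(C)C)cc(O)c12 | intermediate
9 | (4-acetoxyphenyl)boronic acid | CC(=O)Oc1ccc(cc1)B(O)O | starting material
10 | 4-[(2S)-8-geranyl-7-geranyloxy-5-hydroxy-4-oxochroman-2-yl]phenyl acetate | CC(C)=CCC/C(C)=C/COc1cc(O)c2c(c1C/C=C(\C)CCC=C(C)C)O[C@H](c1ccc(OC(C)=O)cc1)CC2=O | intermediate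
11 | (2S)-8-geranyl-7-geranyloxy-5-hydroxy-2-(4-hydroxyphenyl)chroman-4-one | CC(C)=CCC/C(C)=C/COc1cc(O)c2c(c1C/C=C(\C)CCC=C(C)C)O[C@H](c1ccc(O)cc1)CC2=O | target

## Step count and risks

Total steps: 7. Longest linear sequence: 7 (from 1 to 11).

Steps most likely to fail:

**Step 6 (asymmetric 1,4-addition).** Chromone 8 carries a chelated free 5-OH, an allylic aryl ether and a bulky C8 group, so conversion or ee may fall short of the simple-chromone precedent. The sense of induction should also be confirmed on the first run by CD or chiral HPLC; the (R)-ligand is the trivial remedy if it is reversed. The fallback changes the order of events: it sets out from 6 and comes back at 11. The stereocentre is set on the fully protected chromone 6, which has no free phenol and no allylic ether, by the same kind of rhodium/(S)-bisphosphine addition of 9. This gives 4-[(2S)-8-geranyl-5,7-bis(methoxymethoxy)-4-oxochroman-2-yl]phenyl acetate F7. 3 M aq HCl/MeOH at 50 °C then strips both MOM groups and the acetate, giving (2S)-8-geranyl-5,7-dihydroxy-2-(4-hydroxyphenyl)chroman-4-one F8; the flavanone is configurationally stable to acid. A Mitsunobu etherification with geraniol (PPh3, DIAD, THF, 0 °C) takes the most acidic 7-OH at neutral pH and delivers 11 directly.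

**Step 1 (C-geranylation).** O-alkylation and double C-alkylation compete, so the yield is modest (roughly 30–40 %). The fallback sets out from 2 and comes back at 3. Phloroglucinol is protected with MOMCl/NaH (DMF, 0 °C) as 1,3,5-tris(methoxymethoxy)benzene F1. Directed ortho-lithiation (n-BuLi, THF, 0 °C), then CuI (0.1 equiv) and 2, gives 2-geranyl-1,3,5-tris(methoxymethoxy)benzene F2 by SN2 coupling with the E olefin kept. A second lithiation between two MOM-oxy groups and quenching with N-methoxy-N-methylacetamide gives 1-{3-geranyl-2,4,6-tris(methoxymethoxy)phenyl}ethanone F3. 3 M aq HCl/MeOH at 50 °C removes the three MOM groups and gives 3.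

**Step 2 (regioselective bis-protection).** If the small MOM group also reaches the 2-OH, or the regioisomers co-elute, 6-geranyl material is carried forward. The fallback sets out from 3 and comes back at 7. It uses a much bulkier silyl group and fluoride unmasking, which also removes the acidic step 4. i-Pr3SiCl/imidazole (DMF, rt) silylates only the 4- and 6-OH, giving 1-{3-geranyl-2-hydroxy-4,6-bis[(triisopropylsilyl)oxy]phenyl}ethanone F4. DMF-DMA (toluene, 95 °C) gives (2E)-3-(dimethylamino)-1-{3-geranyl-2-hydroxy-4,6-bis[(triisopropylsilyl)oxy]phenyl}prop-2-en-1-one F5. This is closed without isolation (1 M aq HCl, CH2Cl2, rt) to 8-geranyl-5,7-bis[(triisopropylsilyl)oxy]-4H-chromen-4-one F6. Bu4NF/AcOH (THF, 0 °C) then gives 7.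

## Further compounds

F1 | step 1 | 1,3,5-tris(methoxymethoxy)benzene | COCOc1cc(OCOC)cc(OCOC)c1
F2 | step 1 | 2-geranyl-1,3,5-tris(methoxymethoxy)benzene | COCOc1cc(OCOC)c(C/C=C(\C)CCC=C(C)C)c(OCOC)c1
F3 | step 1 | 1-{3-geranyl-2,4,6-tris(methoxymethoxy)phenyl}ethanone | CC(=O)c1c(OCOC)cc(OCOC)c(C/C=C(\C)CCC=C(C)C)c1OCOC
F4 | step 2 | 1-{3-geranyl-2-hydroxy-4,6-bis[(triisopropylsilyl)oxy]phenyl}ethanone | CC(=O)c1c(O[Si](C(C)C)(C(C)C)C(C)C)cc(O[Si](C(C)C)(C(C)C)C(C)C)c(C/C=C(\C)CCC=C(C)C)c1O
F5 | step 2 | (2E)-3-(dimethylamino)-1-{3-geranyl-2-hydroxy-4,6-bis[(triisopropylsilyl)oxy]phenyl}prop-2-en-1-one | CN(C)/C=C/C(=O)c1c(O[Si](C(C)C)(C(C)C)C(C)C)cc(O[Si](C(C)C)(C(C)C)C(C)C)c(C/C=C(\C)CCC=C(C)C)c1O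
F6 | step 2 | 8-geranyl-5,7-bis[(triisopropylsilyl)oxy]-4H-chromen-4-one | O=c1ccoc2c(C/C=C(\C)CCC=C(C)C)c(O[Si](C(C)C)(C(C)C)C(C)C)cc(O[Si](C(C)C)(C(C)C)C(C)C)c12
F7 | step 6 | 4-[(2S)-8-geranyl-5,7-bis(methoxymethoxy)-4-oxochroman-2-yl]phenyl acetate | COCOc1cc(OCOC)c2c(c1C/C=C(\C)CCC=C(C)C)O[C@H](c1ccc(OC(C)=O)cc1)CC2=O
F8 | step 6 | (2S)-8-geranyl-5,7-dihydroxy-2-(4-hydroxyphenyl)chroman-4-one | Oc1cc(O)c2c(c1C/C=C(\C)CCC=C(C)C)O[C@H](c1ccc(O)cc1)CC2=O
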